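**Remark (assumption):** the SMILES is read as epicatechin 3‑O‑gallate‑(4β→8)‑epigallocatechin 3‑O‑gallate‑(4β→8)‑catechin 3‑O‑gallate (top, middle and terminal unit; flavan numbering O1, C2–C4, C4a, C5–C8, C8a in each unit). Compounds 1, 4, 9, 11 and 15 are assumed to be purchasable.

## Retrosynthetic overview

1. The last operation is hydrogenolysis of 22 benzyl ethers from the perbenzylated trimer 32; all galloyl esters are in place before the key step.
2. Enabling feature: in the terminal catechin unit, ring oxygen O1 and the interflavan carbon sit on the neighbouring ring‑A carbons C8a and C8, with the C7 oxygen flanking C8. This is the imprint of an aryne C8≡C8a, so the O1–C8a bond (closing ring C) and the C8–C4(middle) bond are made together by inserting that aryne into the C4–O bond of ether 29, in which O1 already joins C2 of the open‑chain terminal unit to C4 of the middle unit.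
3. Ether 29 comes from silver‑promoted union of the 4‑thio dimer 10 with the acyclic alcohol 28; dimer 10 comes from epicatechin and epigallocatechin by a Lewis‑acid C4→C8 coupling with orthogonal O/S activation at C4.
4. Alcohol 28 (anti diol monogallate carrying an ortho‑silylaryl triflate) comes from 3,5‑bis(benzyloxy)phenol by two directed ortho‑metalations: silicon first, then opening of an erythro epoxy silyl ether made by Sharpless kinetic resolution.
5. Ring order: rings A, B and C of the top and middle units are taken intact from 1 and 4; interflavan bond 1 is formed in step 6; ring C of the terminal unit closes last (step 18), together with interflavan bond 2.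

Key step: step 18

## Route

Step 1
Reactants: 1 (−)-epicatechin
Product: 2 5,7,3',4'-tetra-O-benzyl-(−)-epicatechin
Conditions: BnBr, K2CO3, DMF, 0 °C → rt
Reagents that add atoms: benzyl bromide, BrCc1ccccc1
Why: Williamson O‑benzylation: K2CO3 deprotonates only the four phenols, so the aliphatic 3‑OH stays free and no stereocenter is touched.

Step 2
Reactants: 2 5,7,3',4'-tetra-O-benzyl-(−)-epicatechin
Product: 3 4β-(2-ethoxyethoxy)-5,7,3',4'-tetra-O-benzylepicatechin
Conditions: DDQ, HOCH2CH2OEt, CH2Cl2, rt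
Reagents that add atoms: 2-ethoxyethanol, CCOCCO
Why: DDQ benzylic oxidation: hydride loss from C4 (activated by the 5,7‑dialkoxy ring A) gives a flavan‑4‑yl cation that the alcohol captures anti to the C3 hydroxyl and the C2 aryl group, which sets the 4β (3,4‑trans) center.

Step 3
Reactants: 4 (−)-epigallocatechin
Product: 5 5,7,3',4',5'-penta-O-benzyl-(−)-epigallocatechin
Conditions: BnBr, K2CO3, DMF, 0 °C → rt
Reagents that add atoms: benzyl bromide, BrCc1ccccc1
Why: Williamson O‑benzylation of the five phenols only, as in step 1.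

Step 4
Reactants: 5 5,7,3',4',5'-penta-O-benzyl-(−)-epigallocatechin
Product: 6 4β-(2-ethoxyethoxy)-penta-O-benzylepigallocatechin
Conditions: DDQ, HOCH2CH2OEt, CH2Cl2, rt
Reagents that add atoms: 2-ethoxyethanol, CCOCCO
Why: DDQ benzylic oxidation at C4 with alcohol capture anti to the 3‑OH, as in step 2, sets the 4β center.

Step 5
Reactants: 6 4β-(2-ethoxyethoxy)-penta-O-benzylepigallocatechin
Product: 7 4β-(4-methylphenylthio)-penta-O-benzylepigallocatechin
Conditions: 4-MeC6H4SH, BF3·OEt2 (cat.), CH2Cl2, −78 → −20 °C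
Reagents that add atoms: 4-methylbenzenethiol, Cc1ccc(S)cc1
Why: Lewis‑acid thiolysis (acetal‑type exchange): BF3 ionises the 4‑alkoxy group and the thiol captures the cation again anti to the 3‑OH, leaving a 4β‑thioether that hard Lewis acids do not activate.

Step 6
Reactants: 3 4β-(2-ethoxyethoxy)-5,7,3',4'-tetra-O-benzylepicatechin; 7 4β-(4-methylphenylthio)-penta-O-benzylepigallocatechin
Product: 8 tetra-O-benzylepicatechin-(4β→8)-[penta-O-benzyl-4β-(4-methylphenylthio)epigallocatechin] (both 3-OH free)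
Conditions: BF3·OEt2 (cat.), 7 (3 equiv), CH2Cl2, −78 → −30 °C
Reagents that add atoms: none
Why: Friedel–Crafts coupling of a flavan‑4‑yl cation with an orthogonally masked nucleophile: BF3·OEt2 ionises only the 4‑alkoxy donor 3, the excess of 7 suppresses self‑condensation and reacts at its most nucleophilic carbon C8, and attack anti to the 3‑OH sets the 4β interflavan center.

Step 7
Reactants: 8 the dimer diol; 9 3,4,5-tris(benzyloxy)benzoic acid (two equivalents are taken up, one per hydroxyl)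
Product: 10 3,3''-bis-O-[3,4,5-tris(benzyloxy)benzoyl] derivative of 8
Conditions: 9 (2.5 equiv), DCC, DMAP, CH2Cl2, rt
Reagents that add atoms: 3,4,5-tris(benzyloxy)benzoic acid (compound 9, the second equivalent), OC(=O)c1cc(OCc2ccccc2)c(OCc2ccccc2)c(OCc2ccccc2)c1
Why: Twofold Steglich esterification (DCC/DMAP): each of the two secondary 3‑hydroxyls is acylated by one molecule of acid 9, and no stereocenter is affected.

Step 8
Reactants: 11 3,4-bis(benzyloxy)benzaldehyde
Product: 12 rac-1-[3,4-bis(benzyloxy)phenyl]prop-2-en-1-ol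
Conditions: CH2=CHMgBr, THF, −78 → 0 °C; H2O
Reagents that add atoms: vinylmagnesium bromide, C=C[Mg]Br
Why: Grignard addition to the aldehyde gives the racemic allylic alcohol needed for the resolution.

Step 9
Reactants: 12 rac-1-[3,4-bis(benzyloxy)phenyl]prop-2-en-1-ol
Product: 13 (R)-[3,4-bis(benzyloxy)phenyl][(2S)-oxiran-2-yl]methanol
Conditions: Ti(OiPr)4 (cat.), D-(−)-diisopropyl tartrate, t-BuOOH (0.6 equiv), 4 Å MS, CH2Cl2, −20 °C
Reagents that add atoms: tert-butyl hydroperoxide, CC(C)(C)OO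
Why: Sharpless kinetic resolution by asymmetric epoxidation: with the D‑(−)‑tartrate the (S)‑alcohol is epoxidised much faster and gives the erythro (anti) epoxy alcohol, so the reagent sets both centers (carbinol R, oxirane S) while the (R)‑alcohol is left behind and separated.

Step 10
Reactants: 13 (R)-[3,4-bis(benzyloxy)phenyl][(2S)-oxiran-2-yl]methanol
Product: 14 triethylsilyl ether of 13
Conditions: Et3SiCl, imidazole, CH2Cl2, 0 °C
Reagents that add atoms: chlorotriethylsilane, CC[Si](Cl)(CC)CC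
Why: Silylation of the secondary alcohol; the triethylsilyl ether is chosen because it can later be removed without fluoride.

Step 11
Reactants: 15 3,5-bis(benzyloxy)phenol
Product: 16 3,5-bis(benzyloxy)phenyl N-isopropylcarbamate
Conditions: i-PrNCO, Et3N (cat.), CH2Cl2, rt
Reagents that add atoms: isopropyl isocyanate, CC(C)N=C=O
Why: Addition of the phenol to the isocyanate gives the N–H carbamate that serves as a cleavable directing group.

Step 12
Reactants: 16 3,5-bis(benzyloxy)phenyl N-isopropylcarbamate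
Product: 20 3,5-bis(benzyloxy)-2-(trimethylsilyl)phenyl N-isopropylcarbamate, via N-silyl carbamate 17 (not isolated), via aryllithium 18 (not isolated), via N-silyl C-silyl carbamate 19 (not isolated)
Conditions: TBSOTf, TMEDA, Et2O, 0 °C → rt; n-BuLi (2 equiv), TMEDA, −78 °C; Me3SiCl, −78 °C → rt; aq NaHSO4
Reagents that add atoms: chlorotrimethylsilane, C[Si](C)(C)Cl
Why: Directed ortho‑metalation: the in situ N‑silylated carbamate directs lithiation to the position between the carbamate and a benzyloxy group, Me3SiCl traps the aryllithium, and the acidic work‑up removes the N‑silyl group so that 20 can be purified.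

Step 13
Reactants: 20 3,5-bis(benzyloxy)-2-(trimethylsilyl)phenyl N-isopropylcarbamate; 14 triethylsilyl ether of 13
Product: 24 3,5-bis(benzyloxy)-2-[(2S,3R)-3-[3,4-bis(benzyloxy)phenyl]-2-hydroxy-3-(triethylsilyloxy)propyl]-6-(trimethylsilyl)phenyl N-isopropylcarbamate, via N-trimethylsilyl carbamate 21 (not isolated), via aryllithium 22 (not isolated), via N-trimethylsilyl epoxide adduct 23 (not isolated)
Conditions: Me3SiOSO2CF3, TMEDA, Et2O, 0 °C → rt; n-BuLi (2 equiv), −78 °C; 14, BF3·OEt2, THF, −78 °C; aq citric acid, 0 °C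
Reagents that add atoms: none
Why: Second directed ortho‑metalation at the only remaining position ortho to the carbamate, followed by BF3‑promoted SN2 opening of the terminal epoxide at its CH2 carbon; here the nitrogen is masked in situ as the smaller and more labile N–SiMe3 group, which cold citric acid removes within minutes without harming the triethylsilyl ether, both stereocenters of 14 are untouched, and the boron‑bound alkoxide should not allow silyl migration.

Step 14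
Reactants: 24 the hydroxy carbamate; 9 3,4,5-tris(benzyloxy)benzoic acid
Product: 25 2-O-[3,4,5-tris(benzyloxy)benzoyl] ester of 24
Conditions: 9, DCC, DMAP, CH2Cl2, rt
Reagents that add atoms: none
Why: Steglich esterification of the only free hydroxyl places the galloyl group on the future C3 oxygen with retention.

Step 15
Reactants: 25 the galloylated carbamate
Product: 27 aryl triflate corresponding to 25 (carbamate replaced by OSO2CF3), via phenol 26 (not isolated)
Conditions: DBU, Et2NH, MeCN, 40 °C; PhNTf2, rt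
Reagents that add atoms: N-phenylbis(trifluoromethanesulfonimide), O=S(=O)(N(c1ccccc1)S(=O)(=O)C(F)(F)F)C(F)(F)F
Why: Base‑induced E1cB cleavage of the N–H carbamate (isocyanate scavenged by Et2NH) and triflation of the phenoxide with PhNTf2, the established one‑pot route from ortho‑silyl aryl carbamates to ortho‑silylaryl triflates.

Step 16
Reactants: 27 the silyl triflate
Product: 28 (1R,2S)-1-[3,4-bis(benzyloxy)phenyl]-3-[2,4-bis(benzyloxy)-6-(trifluoromethylsulfonyloxy)-5-(trimethylsilyl)phenyl]-1-hydroxypropan-2-yl 3,4,5-tris(benzyloxy)benzoate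
Conditions: AcOH/THF/H2O (3:1:1), rt
Reagents that add atoms: none
Why: Mild acid hydrolysis of the triethylsilyl ether; fluoride is avoided so that the silyl triflate stays intact, and the ester should not migrate under these conditions.

Step 17
Reactants: 10 the 4-thio dimer digallate; 28 the chain alcohol
Product: 29 4β-O-ether of the dimer digallate with alcohol 28 (thioether replaced by the benzylic oxygen of 28)
Conditions: AgOSO2CF3, 2,6-di-tert-butyl-4-methylpyridine, 4 Å MS, CH2Cl2, −40 → 0 °C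
Reagents that add atoms: none
Why: Thiophilic activation of the benzylic thioether by AgOSO2CF3 (as in thioglycoside and 4‑thioflavan activation) gives the flavan‑4‑yl cation, which alcohol 28 captures on the β face anti to the 3‑O‑galloyl group (3,4‑trans), while the hindered pyridine keeps the medium non‑acidic so that the product ether does not re‑ionise.

Step 18
Reactants: 29 the 4β-O-ether
Product: 32 docosa-O-benzyl derivative of the target (perbenzylated trimer), via aryne 30 (not isolated), via oxonium aryl-anion zwitterion 31 (not isolated)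
Conditions: Bu4N[Ph3SiF2] (TBAT), toluene (0.005 M), rt → 40 °C
Reagents that add atoms: none
Why: Proposed new method: fluoride removes the trimethylsilyl group and expels triflate to give the 3‑benzyloxy aryne 30; the tethered bis‑benzylic ether oxygen adds to the aryne carbon remote from the C7 benzyloxy group (6‑exo‑dig closure of the pyran ring, the only mode the tether allows and also the electronically preferred one because the charge develops ortho to oxygen) to give zwitterion 31, whose flavan‑4‑yl group then moves from oxygen to the neighbouring aryl carbanion (net aryne insertion into the C4–O bond, a 1,3‑shift through a contact ion pair) and so forges the C4–C8 interflavan bond. The closest known reactions are the fluoride‑triggered σ‑insertions of arynes into polarised carbon–heteroatom bonds through onium/aryl‑anion zwitterions (C–N, C–S, and the benzylic C–O bond of aryl epoxides), and chroman formation by addition of tethered oxygen nucleophiles to arynes. The configuration at C4 of the middle unit is controlled by the adjacent 3‑O‑galloyl group (recombination anti to it, as in all 3,4‑trans captures of flavan‑4‑yl cations) and by the ion pair being born on the β face; C2 and C3 of the new ring are not touched. The step needs (a) regioselective aryne capture, secured by the tether and the C7 benzyloxy group, (b) migration of the flavan‑4‑yl group and not of the ring benzylic carbon, secured by the far greater stability of the 2,4,6‑trioxygenated benzylic cation, and (c) C–C collapse faster than protonation or β‑elimination, which an aprotic, non‑acidic medium, an anhydrous fluoride source and high dilution should favour.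

Step 19
Reactants: 32 the perbenzylated trimer
Product: 33 target CNP0321910.1
Conditions: H2 (1 atm), Pd(OH)2/C, THF/MeOH/H2O, rt
Reagents that add atoms: none
Why: Catalytic hydrogenolysis should remove all 22 benzyl ethers over Pd(OH)2/C without touching the three gallate esters or any stereocenter.

## Compound list

1 | (−)-epicatechin | C1c2c(O)cc(O)cc2O[C@H](c2ccc(O)c(O)c2)[C@@H]1O | starting material
2 | 5,7,3',4'-tetra-O-benzyl-(−)-epicatechin | C1c2c(OCc5ccccc5)cc(OCc5ccccc5)cc2O[C@H](c2ccc(OCc5ccccc5)c(OCc5ccccc5)c2)[C@@H]1O | intermediate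
3 | 4β-(2-ethoxyethoxy)-5,7,3',4'-tetra-O-benzylepicatechin | CCOCCO[C@H]1c2c(OCc5ccccc5)cc(OCc5ccccc5)cc2O[C@H](c2ccc(OCc5ccccc5)c(OCc5ccccc5)c2)[C@@H]1O | intermediate
4 | (−)-epigallocatechin | C1c2c(O)cc(O)cc2O[C@H](c2cc(O)c(O)c(O)c2)[C@@H]1O | starting material
5 | 5,7,3',4',5'-penta-O-benzyl-(−)-epigallocatechin | C1c2c(OCc5ccccc5)cc(OCc5ccccc5)cc2O[C@H](c2cc(OCc5ccccc5)c(OCc5ccccc5)c(OCc5ccccc5)c2)[C@@H]1O | intermediate
6 | 4β-(2-ethoxyethoxy)-penta-O-benzylepigallocatechin | CCOCCO[C@H]1c2c(OCc5ccccc5)cc(OCc5ccccc5)cc2O[C@H](c2cc(OCc5ccccc5)c(OCc5ccccc5)c(OCc5ccccc5)c2)[C@@H]1O | intermediate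
7 | 4β-(4-methylphenylthio)-penta-O-benzylepigallocatechin | Cc1ccc(S[C@H]2c3c(OCc5ccccc5)cc(OCc5ccccc5)cc3O[C@H](c3cc(OCc5ccccc5)c(OCc5ccccc5)c(OCc5ccccc5)c3)[C@@H]2O)cc1 | intermediate
8 | tetra-O-benzylepicatechin-(4β→8)-[penta-O-benzyl-4β-(4-methylphenylthio)epigallocatechin], both 3-OH free | Cc1ccc(S[C@H]2c3c(OCc5ccccc5)cc(OCc5ccccc5)c([C@H]4c6c(OCc5ccccc5)cc(OCc5ccccc5)cc6O[C@H](c6ccc(OCc5ccccc5)c(OCc5ccccc5)c6)[C@@H]4O)c3O[C@H](c3cc(OCc5ccccc5)c(OCc5ccccc5)c(OCc5ccccc5)c3)[C@@H]2O)cc1 | intermediate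
9 | 3,4,5-tris(benzyloxy)benzoic acid | OC(=O)c1cc(OCc2ccccc2)c(OCc2ccccc2)c(OCc2ccccc2)c1 | starting material
10 | 3,3''-bis-O-[3,4,5-tris(benzyloxy)benzoyl] derivative of 8 | Cc1ccc(S[C@H]2c3c(OCc5ccccc5)cc(OCc5ccccc5)c([C@H]4c6c(OCc5ccccc5)cc(OCc5ccccc5)cc6O[C@H](c6ccc(OCc5ccccc5)c(OCc5ccccc5)c6)[C@@H]4OC(=O)c6cc(OCc5ccccc5)c(OCc5ccccc5)c(OCc5ccccc5)c6)c3O[C@H](c3cc(OCc5ccccc5)c(OCc5ccccc5)c(OCc5ccccc5)c3)[C@@H]2OC(=O)c3cc(OCc5ccccc5)c(OCc5ccccc5)c(OCc5ccccc5)c3)cc1 | intermediate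
11 | 3,4-bis(benzyloxy)benzaldehyde | O=Cc1ccc(OCc2ccccc2)c(OCc2ccccc2)c1 | starting material
12 | rac-1-[3,4-bis(benzyloxy)phenyl]prop-2-en-1-ol | C=CC(O)c1ccc(OCc2ccccc2)c(OCc2ccccc2)c1 | intermediate
13 | (R)-[3,4-bis(benzyloxy)phenyl][(2S)-oxiran-2-yl]methanol | O[C@H](c1ccc(OCc2ccccc2)c(OCc2ccccc2)c1)[C@@H]1CO1 | intermediate
14 | triethylsilyl ether of 13 | CC[Si](CC)(CC)O[C@H](c1ccc(OCc2ccccc2)c(OCc2ccccc2)c1)[C@@H]1CO1 | intermediate
15 | 3,5-bis(benzyloxy)phenol | Oc1cc(OCc2ccccc2)cc(OCc2ccccc2)c1 | starting material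
16 | 3,5-bis(benzyloxy)phenyl N-isopropylcarbamate | CC(C)NC(=O)Oc1cc(OCc2ccccc2)cc(OCc2ccccc2)c1 | intermediate
17 | N-(tert-butyldimethylsilyl) derivative of 16 (not isolated) | CC(C)N([Si](C)(C)C(C)(C)C)C(=O)Oc1cc(OCc2ccccc2)cc(OCc2ccccc2)c1 | intermediate
18 | 2-lithio derivative of 17 (not isolated) | CC(C)N([Si](C)(C)C(C)(C)C)C(=O)Oc1cc(OCc2ccccc2)cc(OCc2ccccc2)c1[Li] | intermediate
19 | N-(tert-butyldimethylsilyl) derivative of 20 (not isolated) | CC(C)N([Si](C)(C)C(C)(C)C)C(=O)Oc1cc(OCc2ccccc2)cc(OCc2ccccc2)c1[Si](C)(C)C | intermediate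
20 | 3,5-bis(benzyloxy)-2-(trimethylsilyl)phenyl N-isopropylcarbamate | CC(C)NC(=O)Oc1cc(OCc2ccccc2)cc(OCc2ccccc2)c1[Si](C)(C)C | intermediate
21 | N-(trimethylsilyl) derivative of 20 (not isolated) | CC(C)N([Si](C)(C)C)C(=O)Oc1cc(OCc2ccccc2)cc(OCc2ccccc2)c1[Si](C)(C)C | intermediate
22 | 6-lithio derivative of 21 (not isolated) | CC(C)N([Si](C)(C)C)C(=O)Oc1c([Li])c(OCc2ccccc2)cc(OCc2ccccc2)c1[Si](C)(C)C | intermediate
23 | N-(trimethylsilyl) derivative of 24 (not isolated) | CC[Si](CC)(CC)O[C@H](c1ccc(OCc2ccccc2)c(OCc2ccccc2)c1)[C@@H](O)Cc1c(OCc2ccccc2)cc(OCc2ccccc2)c([Si](C)(C)C)c1OC(=O)N(C(C)C)[Si](C)(C)C | intermediate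
24 | 3,5-bis(benzyloxy)-2-[(2S,3R)-3-[3,4-bis(benzyloxy)phenyl]-2-hydroxy-3-(triethylsilyloxy)propyl]-6-(trimethylsilyl)phenyl N-isopropylcarbamate | CC[Si](CC)(CC)O[C@H](c1ccc(OCc2ccccc2)c(OCc2ccccc2)c1)[C@@H](O)Cc1c(OCc2ccccc2)cc(OCc2ccccc2)c([Si](C)(C)C)c1OC(=O)NC(C)C | intermediate
25 | 2-O-[3,4,5-tris(benzyloxy)benzoyl] ester of 24 | CC[Si](CC)(CC)O[C@H](c1ccc(OCc2ccccc2)c(OCc2ccccc2)c1)[C@@H](OC(=O)c1cc(OCc2ccccc2)c(OCc2ccccc2)c(OCc2ccccc2)c1)Cc1c(OCc2ccccc2)cc(OCc2ccccc2)c([Si](C)(C)C)c1OC(=O)NC(C)C | intermediate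
26 | phenol from carbamate cleavage of 25 (not isolated) | CC[Si](CC)(CC)O[C@H](c1ccc(OCc2ccccc2)c(OCc2ccccc2)c1)[C@@H](OC(=O)c1cc(OCc2ccccc2)c(OCc2ccccc2)c(OCc2ccccc2)c1)Cc1c(OCc2ccccc2)cc(OCc2ccccc2)c([Si](C)(C)C)c1O | intermediate
27 | aryl triflate of 26 | CC[Si](CC)(CC)O[C@H](c1ccc(OCc2ccccc2)c(OCc2ccccc2)c1)[C@@H](OC(=O)c1cc(OCc2ccccc2)c(OCc2ccccc2)c(OCc2ccccc2)c1)Cc1c(OCc2ccccc2)cc(OCc2ccccc2)c([Si](C)(C)C)c1OS(=O)(=O)C(F)(F)F | intermediate
28 | (1R,2S)-1-[3,4-bis(benzyloxy)phenyl]-3-[2,4-bis(benzyloxy)-6-(trifluoromethylsulfonyloxy)-5-(trimethylsilyl)phenyl]-1-hydroxypropan-2-yl 3,4,5-tris(benzyloxy)benzoate | O[C@H](c1ccc(OCc2ccccc2)c(OCc2ccccc2)c1)[C@@H](OC(=O)c1cc(OCc2ccccc2)c(OCc2ccccc2)c(OCc2ccccc2)c1)Cc1c(OCc2ccccc2)cc(OCc2ccccc2)c([Si](C)(C)C)c1OS(=O)(=O)C(F)(F)F | intermediate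
29 | 4β-O-ether of the dimer digallate with alcohol 28 | O=C(O[C@@H]1[C@@H](O[C@H](c2ccc(OCc5ccccc5)c(OCc5ccccc5)c2)[C@@H](OC(=O)c2cc(OCc5ccccc5)c(OCc5ccccc5)c(OCc5ccccc5)c2)Cc2c(OCc5ccccc5)cc(OCc5ccccc5)c([Si](C)(C)C)c2OS(=O)(=O)C(F)(F)F)c2c(OCc5ccccc5)cc(OCc5ccccc5)c([C@H]3c4c(OCc5ccccc5)cc(OCc5ccccc5)cc4O[C@H](c4ccc(OCc5ccccc5)c(OCc5ccccc5)c4)[C@@H]3OC(=O)c3cc(OCc5ccccc5)c(OCc5ccccc5)c(OCc5ccccc5)c3)c2O[C@@H]1c1cc(OCc5ccccc5)c(OCc5ccccc5)c(OCc5ccccc5)c1)c1cc(OCc5ccccc5)c(OCc5ccccc5)c(OCc5ccccc5)c1 | intermediate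
30 | aryne formed from 29 (not isolated) | O=C(O[C@@H]1[C@@H](O[C@H](c2ccc(OCc5ccccc5)c(OCc5ccccc5)c2)[C@@H](OC(=O)c2cc(OCc5ccccc5)c(OCc5ccccc5)c(OCc5ccccc5)c2)CC2=C(OCc5ccccc5)C=C(OCc5ccccc5)C#C2)c2c(OCc5ccccc5)cc(OCc5ccccc5)c([C@H]3c4c(OCc5ccccc5)cc(OCc5ccccc5)cc4O[C@H](c4ccc(OCc5ccccc5)c(OCc5ccccc5)c4)[C@@H]3OC(=O)c3cc(OCc5ccccc5)c(OCc5ccccc5)c(OCc5ccccc5)c3)c2O[C@@H]1c1cc(OCc5ccccc5)c(OCc5ccccc5)c(OCc5ccccc5)c1)c1cc(OCc5ccccc5)c(OCc5ccccc5)c(OCc5ccccc5)c1 | intermediate
31 | oxonium/aryl-anion zwitterion (not isolated) | O=C(O[C@@H]1[C@@H]([O+]2[C@H](c6ccc(OCc5ccccc5)c(OCc5ccccc5)c6)[C@@H](OC(=O)c6cc(OCc5ccccc5)c(OCc5ccccc5)c(OCc5ccccc5)c6)CC6=C(OCc5ccccc5)C=C(OCc5ccccc5)[C-]=C62)c2c(OCc5ccccc5)cc(OCc5ccccc5)c([C@H]3c4c(OCc5ccccc5)cc(OCc5ccccc5)cc4O[C@H](c4ccc(OCc5ccccc5)c(OCc5ccccc5)c4)[C@@H]3OC(=O)c3cc(OCc5ccccc5)c(OCc5ccccc5)c(OCc5ccccc5)c3)c2O[C@@H]1c1cc(OCc5ccccc5)c(OCc5ccccc5)c(OCc5ccccc5)c1)c1cc(OCc5ccccc5)c(OCc5ccccc5)c(OCc5ccccc5)c1 | intermediate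
32 | docosa-O-benzyl derivative of the target | O=C(O[C@@H]1[C@@H](c2c(OCc5ccccc5)cc(OCc5ccccc5)c3c2O[C@H](c2ccc(OCc5ccccc5)c(OCc5ccccc5)c2)[C@@H](OC(=O)c2cc(OCc5ccccc5)c(OCc5ccccc5)c(OCc5ccccc5)c2)C3)c2c(OCc5ccccc5)cc(OCc5ccccc5)c([C@H]3c4c(OCc5ccccc5)cc(OCc5ccccc5)cc4O[C@H](c4ccc(OCc5ccccc5)c(OCc5ccccc5)c4)[C@@H]3OC(=O)c3cc(OCc5ccccc5)c(OCc5ccccc5)c(OCc5ccccc5)c3)c2O[C@@H]1c1cc(OCc5ccccc5)c(OCc5ccccc5)c(OCc5ccccc5)c1)c1cc(OCc5ccccc5)c(OCc5ccccc5)c(OCc5ccccc5)c1 | intermediate
33 | CNP0321910.1 | O=C(O[C@@H]1[C@@H](c2c(O)cc(O)c3c2O[C@H](c2ccc(O)c(O)c2)[C@@H](OC(=O)c2cc(O)c(O)c(O)c2)C3)c2c(O)cc(O)c([C@H]3c4c(O)cc(O)cc4O[C@H](c4ccc(O)c(O)c4)[C@@H]3OC(=O)c3cc(O)c(O)c(O)c3)c2O[C@@H]1c1cc(O)c(O)c(O)c1)c1cc(O)c(O)c(O)c1 | target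

## Step count and risks

Total step count: 19. Longest linear sequence: 10 steps (8, 9, 10, 13, 14, 15, 16, 17, 18, 19).

**Risk 1: step 18 (proposed new method).** After the ether oxygen has added to the aryne, proton capture by the aryl anion or β‑elimination/fragmentation of the oxonium may outrun the 1,3‑shift. The crowded ether oxygen may also trap the aryne too slowly, so that intermolecular aryne consumption wins. The fallback uses known chemistry, sets out from 28 and 10 and comes back at 32. Fluoride (CsF, MeCN, rt) converts 28 into the hydroxy aryne F1, which is not isolated; its tethered hydroxyl adds across the aryne to give 5,7,3',4'-tetra-O-benzylcatechin 3-O-[3,4,5-tris(benzyloxy)benzoate] F2, a chroman‑forming aryne cyclisation of a known type. The classical silver‑promoted Friedel–Crafts coupling of the 4‑thio donor 10 with an excess of F2 (AgOSO2CF3, CH2Cl2, −40 → 0 °C) should then form the C4–C8 bond anti to the 3‑O‑galloyl group and deliver 32.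

**Risk 2: step 17.** The hindered secondary alcohol may fail to capture the hindered flavan‑4‑yl cation. Competing processes are C‑alkylation by free C8/C6 positions (oligomerisation), orthoester formation through the participating gallate, and re‑ionisation of the product ether. The fallback gives up the oxygen link, sets out from 10 and comes back at 32. Commercial (+)-catechin is benzylated (BnBr, K2CO3, DMF) to 5,7,3',4'-tetra-O-benzyl-(+)-catechin F3. Its C8 is coupled with 10 (AgOSO2CF3, excess F3) to the perbenzylated trimer with a free terminal 3‑hydroxyl F4. Steglich esterification of F4 with 9 (DCC, DMAP) gives 32.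

**Risk 3: step 13.** Epoxide opening by the crowded aryllithium 22 may be slow, which would let anionic ortho‑Fries rearrangement of the carbamate, α‑metalation/Wittig rearrangement of benzyl ethers, or silyl migration between the vicinal oxygens take over. The fallback reverses the order of the two metalations, sets out from 16 and 14 and comes back at 24. Carbamate 16 is N‑silylated and lithiated exactly as in step 12 (through 17 and 18). The less hindered aryllithium 18 opens 14 (BF3·OEt2, −78 °C) to the N‑silyl adduct F5 (not isolated), which the citric acid work‑up hydrolyses to the ring‑unsilylated hydroxy carbamate F6. Its hydroxyl is capped (Me3SiCl, imidazole) as the trimethylsilyl ether F7. N‑Silylation as in step 13 (Me3SiOSO2CF3, TMEDA) to the N‑trimethylsilyl carbamate F8 (not isolated), lithiation at the only free position ortho to the carbamate to the aryllithium F9 (not isolated) and a Me3SiCl quench give the fully silylated carbamate F10 (not isolated). The citric acid work‑up cleaves its N–SiMe3 and O–SiMe3 bonds but not the triethylsilyl ether, returning 24.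

## Further compounds

F1 | step 18 | hydroxy aryne formed from 28 (not isolated) | O[C@H](c1ccc(OCc2ccccc2)c(OCc2ccccc2)c1)[C@@H](OC(=O)c1cc(OCc2ccccc2)c(OCc2ccccc2)c(OCc2ccccc2)c1)CC1=C(OCc2ccccc2)C=C(OCc2ccccc2)C#C1
F2 | step 18 | 5,7,3',4'-tetra-O-benzylcatechin 3-O-[3,4,5-tris(benzyloxy)benzoate] | C1c2c(OCc5ccccc5)cc(OCc5ccccc5)cc2O[C@H](c2ccc(OCc5ccccc5)c(OCc5ccccc5)c2)[C@H]1OC(=O)c1cc(OCc5ccccc5)c(OCc5ccccc5)c(OCc5ccccc5)c1
F3 | step 17 | 5,7,3',4'-tetra-O-benzyl-(+)-catechin | C1c2c(OCc5ccccc5)cc(OCc5ccccc5)cc2O[C@H](c2ccc(OCc5ccccc5)c(OCc5ccccc5)c2)[C@H]1O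
F4 | step 17 | perbenzylated trimer with a free terminal 3-hydroxyl | O=C(O[C@@H]1[C@@H](c2c(OCc5ccccc5)cc(OCc5ccccc5)c3c2O[C@H](c2ccc(OCc5ccccc5)c(OCc5ccccc5)c2)[C@@H](O)C3)c2c(OCc5ccccc5)cc(OCc5ccccc5)c([C@H]3c4c(OCc5ccccc5)cc(OCc5ccccc5)cc4O[C@H](c4ccc(OCc5ccccc5)c(OCc5ccccc5)c4)[C@@H]3OC(=O)c3cc(OCc5ccccc5)c(OCc5ccccc5)c(OCc5ccccc5)c3)c2O[C@@H]1c1cc(OCc5ccccc5)c(OCc5ccccc5)c(OCc5ccccc5)c1)c1cc(OCc5ccccc5)c(OCc5ccccc5)c(OCc5ccccc5)c1
F5 | step 13 | N-silyl adduct of 18 and 14 (not isolated) | CC[Si](CC)(CC)O[C@H](c1ccc(OCc2ccccc2)c(OCc2ccccc2)c1)[C@@H](O)Cc1c(OCc2ccccc2)cc(OCc2ccccc2)cc1OC(=O)N(C(C)C)[Si](C)(C)C(C)(C)C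
F6 | step 13 | ring-unsilylated hydroxy carbamate | CC[Si](CC)(CC)O[C@H](c1ccc(OCc2ccccc2)c(OCc2ccccc2)c1)[C@@H](O)Cc1c(OCc2ccccc2)cc(OCc2ccccc2)cc1OC(=O)NC(C)C
F7 | step 13 | trimethylsilyl ether of F6 | CC[Si](CC)(CC)O[C@H](c1ccc(OCc2ccccc2)c(OCc2ccccc2)c1)[C@@H](O[Si](C)(C)C)Cc1c(OCc2ccccc2)cc(OCc2ccccc2)cc1OC(=O)NC(C)C
F8 | step 13 | N-trimethylsilyl carbamate from F7 (not isolated) | CC[Si](CC)(CC)O[C@H](c1ccc(OCc2ccccc2)c(OCc2ccccc2)c1)[C@@H](O[Si](C)(C)C)Cc1c(OCc2ccccc2)cc(OCc2ccccc2)cc1OC(=O)N(C(C)C)[Si](C)(C)C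
F9 | step 13 | aryllithium from F8 (not isolated) | CC[Si](CC)(CC)O[C@H](c1ccc(OCc2ccccc2)c(OCc2ccccc2)c1)[C@@H](O[Si](C)(C)C)Cc1c(OCc2ccccc2)cc(OCc2ccccc2)c([Li])c1OC(=O)N(C(C)C)[Si](C)(C)C
F10 | step 13 | fully silylated carbamate (not isolated) | CC[Si](CC)(CC)O[C@H](c1ccc(OCc2ccccc2)c(OCc2ccccc2)c1)[C@@H](O[Si](C)(C)C)Cc1c(OCc2ccccc2)cc(OCc2ccccc2)c([Si](C)(C)C)c1OC(=O)N(C(C)C)[Si](C)(C)C
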